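The readings are calculated with made-up constants; the scatter is artificial.

At early times in the theta run, substrate passes into open intermediate, 94 % and 9 % at 0.667 min, while product reads 2 % at its highest, with a scatter of 2 percentage points.

the same everywhere: substrate 0.20 M; free catalyst 19 mM

| flask | reagent | second catalyst | remark | time |
|---|---|---|---|---|
| theta | 0.11 M | 1 mM | run made earlier |  |
| south-east | 0.160 M | 1.0 mM |  | 2.5 min |
| north-west | 0.240 M | 1.0 mM |  | 2.5 min |
| north-east | 0.360 M | 1.0 mM |  | 2.5 min |

theta run (percent of the substrate charged)

| time / min | product / % | substrate / % | open intermediate / % |
|---|---|---|---|
| 0.200 | 1 | 97 | 2 |
| 0.667 | 0 | 94 | 9 |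
| 1.33 | 2 | 82 | 19 |
| 2.00 | 0 | 73 | 27 |
| 2.50 | 0 | 68 | 31 |

(readings scatter by 2 percentage points)

- for product the idle adduct is counted in
- the analysis behind the earlier runs scatters by 2 percentage points, standard deviation
- steps thought possible: second catalyst + open intermediate <-> catalyst intermediate; reagent + product <-> idle adduct; substrate + free catalyst -> free catalyst + open intermediate; 2 second catalyst <-> resting dimer; reagent + catalyst intermediate -> second catalyst + product

- which of these there is most of at the end, counted by the substrate in it, south-east (substrate / product / open intermediate)
- which of these there is most of at the end, counted by the substrate in it, north-west (substrate / product / open intermediate)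
- which of these there is most of at the end, counted by the substrate in it, north-east (substrate / product / open intermediate)
- the largest of these amounts at the end, in percent of the substrate charged, south-east
- the largest of these amounts at the end, in percent of the substrate charged, north-west
- the largest of these amounts at the end, in percent of the substrate charged, north-east

I turn the question round: what has to be true for substrate not to be the largest amount at 2.5 min? The zero of my scale is the even flask, where substrate and open intermediate hold half each. The opening step has free catalyst on both sides and no reagent in it, so in each flask I treat the fall of substrate as pseudo-first-order, with the free catalyst of theta. I call crossing time the time in which substrate falls to half of its charge at that free catalyst. From the theta reading of 68 % at 2.50 min, a reading with its scatter, it is 4.49 min.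

While product stays as small as theta shows, open intermediate leads once the crossing time comes under the time of the flask. Here it stands above, by a factor of 1.80. So I commit to substrate in south-east, north-west and north-east, at the theta reading of 68 %.

The forecast names substrate for each of them too, at 68 %, with a range from 65.5 % to 70.5 %. Its ground is this: “Opening uses only substrate and free catalyst, so reagent should not change it.”

South-east, north-west and north-east end with substrate largest, at 69.4 %, 69.4 % and 69.4 %.

    second catalyst + open intermediate ⇌ catalyst intermediate (K = 240 L mol⁻¹, k = 590 L mol⁻¹ min⁻¹)
    reagent + product ⇌ idle adduct, settled at all times (K = 3.60 L mol⁻¹)
    substrate + free catalyst → free catalyst + open intermediate (k = 7.70 L mol⁻¹ min⁻¹)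
    2 second catalyst ⇌ resting dimer, settled at all times (K = 1.20 × 10⁶ L mol⁻¹)
    reagent + catalyst intermediate → second catalyst + product (k = 8.20 L mol⁻¹ min⁻¹)

The north-east recipe with 0.076 M of free catalyst, a factor of 4.00 on the charge, should cross in 1.12 min, under 2.5 min, and that flask ends with open intermediate ahead, 76.1 % against 23.2 % of substrate. North-east itself is not at rest at 2.5 min. At 25.0 min, ten times that time, the crossing time gives 2.11 % of substrate, and north-east holds 2.58 % after 25.0 min. Open intermediate stands at 88.0 % then, and product, idle adduct counted in, at 9.22 %.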